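The ratio of the rate constant of substrate + partner B to that of partner B + partner A, s = 4.01, is the selectivity factor of this flask: both steps draw on the same free partner B, so in a closed flask the fraction of substrate left equals x, the fraction of partner A left, raised to the power s.

all flasks: substrate 1.0 mM; partner B 2.00 mM
- larch: partner A 0.800 mM; time 1.5 min; a closed flask charged with all of it at once and left for 1.5 min
- oak: partner A 0.800 mM (fed, over 1.20 min); time 1.5 min; all but partner A at the start; partner A goes in evenly over 1.20 min, the run ends at 1.5 min
- ash: partner A 0.800 mM; time 1.5 min; plug flow through a tube for 1.5 min, no back-mixing
- cedar: partner A 0.800 mM; a single well-mixed tank run continuously and read at steady state, 1.5 min in it on average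

- the set-up with the highest amount of open intermediate at the outlet or at the end, in percent of the substrate put in ("none" if the first two lie within 2 percentage points) (larch / oak / ash / cedar / none)
- amount of open intermediate at the outlet or at the end, in percent of the substrate put in, larch
- amount of open intermediate at the outlet or at the end, in percent of the substrate put in, oak
- amount of open intermediate at the outlet or at the end, in percent of the substrate put in, ash
- amount of open intermediate at the outlet or at the end, in percent of the substrate put in, cedar

- the stated concentrations are those of everything mixed, before any reaction; amounts are the same in each set-up
- the feed brings no volume worth counting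
- run time (larch): 1.5 min

    open intermediate + second intermediate → target (k1 = 121 M⁻¹ s⁻¹)
    substrate + partner B → open intermediate (k2 = 141 M⁻¹ s⁻¹)
    partner B ⇌ dormant form (K3 = 0.395, k3 = 0.176 s⁻¹)
    partner B + partner A → second intermediate (k4 = 35.2 M⁻¹ s⁻¹)

In the first instants of larch, partner B and dormant form share themselves out with a relaxation half-life of 1.12 s, shorter than the 2.5 s half-life of substrate by its step with partner B alone at the charged concentrations, so my reckoning holds a steady share f = 71.7% of their pool free from then on. In the middle of larch the rule puts substrate ahead: at x = 0.5 it stands at 6.21%, and the pool is then close to the excess e of partner B over substrate and partner A, 0.200 mM, plus the partner A still present. My reckoning takes that pool from the start, which ignores the substrate's extra partner B in the early seconds and so leaves x somewhat high. With k_A = 35.2 M⁻¹ s⁻¹, integration gives G = exp(−e·k_A·f·t) = 0.635 and x = e·G/(c(partner B) − c(substrate) − c(partner A)·G) = 25.8%, hence 0.437% of the substrate left.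

Towards the end of larch the balance matters: open intermediate equals substrate gone, less partner A gone, plus second intermediate standing. That is 40.2% before the last term. Taking second intermediate as used as fast as it is made gives 0.0435 mM, so I commit to 44.6% for larch. Ash, a tube without back-mixing, repeats larch with distance for time. In oak a portion of partner A stays 0.900 min on average; putting that time into the same line, roughly, and counting substrate as gone, gives x = 39.0% and open intermediate 57.7%, more than my figure for larch. For cedar my reckoning stops.

The forecast gives 43% for larch, 56% for oak, 43% for ash and 46% for cedar, and names oak, since “Feeding A slowly keeps it low and starves the step that makes the second intermediate”. Its figure for larch is lower than mine, and so is its figure for oak.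

The simulation gives 42.7% for larch, 59.9% for oak, 42.7% for ash and 45.7% for cedar, with oak best.

In larch partner A ends at 23.2% of its charge, and that raised to s is 0.286%, where substrate stands at 0.288%. The neighbour of larch charged with 0.48 mM of partner A has e = 0.520 mM, so the same line gives x = 18.7% and open intermediate 62.7%. That flask ends with partner A at 16.4%, which raised to s is 0.0710%, with substrate at 0.0716% and open intermediate at 61.8%.

The numbers are invented; the result is computed.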